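**Plan**

- Retrosynthesis: the two phenolic silyl ethers are removed first. Then the C3–O bond is cut (enol ether oxidation), then the C2–C1' bond between the chromanone and the catechol ring, and last the geranyl O–CH2 bond. This leads to 7-hydroxychromone, geranyl bromide and 4-bromocatechol.
- Enabling feature: C2 carries the aryl group and is the β-carbon of the C4 ketone inside the pyranone ring (O1–C2–C3–C4=O). The C2–C1' bond is therefore the retron of a 1,4-addition of an aryl nucleophile to the flat, achiral chromone O1–C2=C3–C4=O.
- Forward: the benzopyranone ring is bought intact and no ring is formed in the route. The geranyl chain goes onto O7 first, the aryl ring is joined to C2 by catalytic asymmetric conjugate addition, C3 is oxygenated through the silyl enol ether, and the catechol is unmasked last.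
- Stereochemistry: C2 comes from the chiral Pd/pyridine-oxazoline catalyst (2S in the flavanone, which is the 2R arrangement of the target once C3 carries oxygen). C3 is relayed from C2: the oxidant adds anti to the aryl group and gives the trans (2R,3R) isomer, which is also the more stable one. The E alkene is bought with geranyl bromide.

Key step: step 4

Remark on the chemistry (assumption): the facial preference of the Pd/t-BuPyOX catalyst on the chromone is taken to parallel that on cyclic enones, which calls for the (R)-ligand to reach the 2S flavanone. Should a test run show the opposite sense, the (S)-ligand is used and nothing else changes. 7-Hydroxychromone, geranyl bromide and 4-bromocatechol are taken as purchased.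

**Route**

Step 1
Reactants: 1 7-hydroxy-4H-chromen-4-one (7-hydroxychromone); 2 geranyl bromide, (2E)-1-bromo-3,7-dimethylocta-2,6-diene
Product: 3 7-{[(2E)-3,7-dimethylocta-2,6-dien-1-yl]oxy}-4H-chromen-4-one (7-geranyloxychromone)
Conditions: K2CO3 (1.5 equiv), 2 (1.1 equiv), acetone, reflux
Reagents that add atoms: none
Why: Williamson ether synthesis, in which the acidic 7-OH (conjugated to the C4 carbonyl through C4a) is deprotonated by carbonate and the phenoxide displaces the primary allylic bromide by SN2, so the E geometry is kept, while carbonate in acetone is too weak a nucleophile to open the chromone ring.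

Step 2
Reactants: 4 4-bromobenzene-1,2-diol (4-bromocatechol)
Product: 5 4-bromo-1,2-bis(tert-butyldimethylsilyloxy)benzene
Conditions: TBSCl (2.4 equiv), imidazole (5 equiv), DMF, rt
Reagents that add atoms: tert-butyldimethylsilyl chloride CC(C)(C)[Si](C)(C)Cl
Why: Imidazole-promoted O-silylation of both phenols (standard silyl ether formation) masks the catechol as ethers that should tolerate the organolithium, Pd(II), silyl triflate and dioxirane steps and can be removed at the end without acid, hydrogen or strong base, none of which the geranyl ether or the dihydroflavonol would tolerate.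

Step 3
Reactants: 5 4-bromo-1,2-bis(tert-butyldimethylsilyloxy)benzene
Product: 8 [3,4-bis(tert-butyldimethylsilyloxy)phenyl]boronic acid, via aryllithium 6 (not isolated), via lithium aryltriisopropoxyborate 7 (not isolated)
Conditions: n-BuLi (1.05 equiv), THF, −78 °C; B(OiPr)3 (1.5 equiv), −78 °C to rt; 1 M HCl to pH 5, 0 °C
Reagents that add atoms: triisopropyl borate CC(C)OB(OC(C)C)OC(C)C (boron); water O (the two boron-bound oxygens); n-butyllithium [Li]CCCC (lithium of 6 and 7 only)
Why: Bromine–lithium exchange, borylation of the aryllithium with a trialkyl borate and mild hydrolysis is the standard route to arylboronic acids, and because lithium sits meta and para to the silyloxy groups the ortho-specific anionic O-to-C silyl shift cannot intervene, while the brief pH 5 hydrolysis should leave the aryl silyl ethers intact.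

Step 4
Reactants: 3 7-geranyloxychromone; 8 [3,4-bis(tert-butyldimethylsilyloxy)phenyl]boronic acid (2 equiv)
Product: 9 (2S)-2-[3,4-bis(tert-butyldimethylsilyloxy)phenyl]-7-{[(2E)-3,7-dimethylocta-2,6-dien-1-yl]oxy}-2,3-dihydro-4H-chromen-4-one
Conditions: Pd(OCOCF3)2 (5 mol%), (R)-t-BuPyOX [(R)-4-tert-butyl-2-(pyridin-2-yl)-4,5-dihydrooxazole] (6 mol%), NH4PF6 (30 mol%), H2O (5 equiv), ClCH2CH2Cl, 60 °C
Reagents that add atoms: none
Why: The aryl group passes from boron to the cationic Pd(II)–pyridine-oxazoline complex, the aryl–Pd bond adds across C2=C3 of the chromone with the aryl group going to C2 (the β-carbon of the vinylogous ester O1–C2=C3–C4=O), and the palladium enolate is protonated by water, which returns the Pd(II) hydroxide without a change of oxidation state. The closest known reaction type is the Pd(II)/t-BuPyOX-catalysed asymmetric conjugate addition of arylboronic acids to chromones to give flavanones, a relative of the Hayashi–Miyaura 1,4-addition. No ring is closed, since the pyranone ring is present from the start. The only new stereocenter, C2, is set under catalyst control in the enantio-determining carbopalladation, where the tert-butyl group of the oxazoline leaves one enantioface of the chromone open, and the (R)-ligand is expected to deliver 2S. The step needs 1,4- over 1,2-addition and chemoselectivity for the chromone alkene over the two geranyl alkenes; the substrate secures both because only C2=C3 is polarised by the carbonyl and can insert into the aryl–Pd cation, and flavone formation is blocked because the only β-hydrogen (on C2) is anti to palladium after syn insertion. The neutral, water-containing medium also avoids opening of the product to the 2'-hydroxychalcone, which would erase C2.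

Step 5
Reactants: 9 (2S)-flavanone from step 4
Product: 12 (2R,3R)-2-[3,4-bis(tert-butyldimethylsilyloxy)phenyl]-7-{[(2E)-3,7-dimethylocta-2,6-dien-1-yl]oxy}-3-hydroxy-2,3-dihydro-4H-chromen-4-one, via silyl enol ether 10 (not isolated), via silyloxy epoxide 11 (not isolated)
Conditions: TMSOTf (1.2 equiv), Et3N (1.5 equiv), CH2Cl2, 0 °C; volatiles removed, pentane filtration; DMDO (1.05 equiv, in acetone), CH2Cl2, −78 to −40 °C; 10% aq. citric acid, THF, 0 °C
Reagents that add atoms: dimethyldioxirane CC1(C)OO1 (the C3 oxygen); trimethylsilyl trifluoromethanesulfonate C[Si](C)(C)OS(=O)(=O)C(F)(F)F (the SiMe3 group of 10 and 11 only)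
Why: Rubottom oxidation, in which soft enolisation gives the 4-silyloxy-2H-chromene 10 without a free enolate that could expel the O1 phenoxide, the dioxirane epoxidises this aryl-conjugated enol ether (expected to be far more nucleophilic than the two isolated trisubstituted geranyl alkenes at −78 °C with one equivalent of oxidant) on the face of C3=C4 opposite to the C2 aryl group, and mild acid opens silyloxy epoxide 11 to the ketol, so that the new C3–O bond is trans to the aryl group (3R), which is also the thermodynamically preferred diequatorial arrangement.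

Step 6
Reactants: 12 bis-silyl dihydroflavonol from step 5
Product: 13 (2R,3R)-2-(3,4-dihydroxyphenyl)-7-{[(2E)-3,7-dimethylocta-2,6-dien-1-yl]oxy}-3-hydroxy-2,3-dihydro-4H-chromen-4-one (the target)
Conditions: TBAF (2.2 equiv), AcOH (2.6 equiv), THF, 0 °C, argon; pH 5 buffer work-up
Reagents that add atoms: none
Why: Fluoride cleavage of the two aryl silyl ethers (Si–F bond formation) with acetic acid present protonates each phenoxide as it forms, so that neither the quinone-methide ring opening that would scramble C2 and C3 nor base-induced dehydrogenation to the flavonol should set in, while the geranyl ether, both alkenes and the ketol are inert to buffered fluoride.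

**Compound list**

1 | 7-hydroxy-4H-chromen-4-one (7-hydroxychromone) | O=c1ccoc2cc(O)ccc12 | starting material
2 | geranyl bromide, (2E)-1-bromo-3,7-dimethylocta-2,6-diene | CC(C)=CCC/C(C)=C/CBr | starting material
3 | 7-{[(2E)-3,7-dimethylocta-2,6-dien-1-yl]oxy}-4H-chromen-4-one | CC(C)=CCC/C(C)=C/COc1ccc2c(c1)occc2=O | intermediate
4 | 4-bromobenzene-1,2-diol (4-bromocatechol) | Oc1ccc(Br)cc1O | starting material
5 | 4-bromo-1,2-bis(tert-butyldimethylsilyloxy)benzene | CC(C)(C)[Si](C)(C)Oc1ccc(Br)cc1O[Si](C)(C)C(C)(C)C | intermediate
6 | [3,4-bis(tert-butyldimethylsilyloxy)phenyl]lithium (formed in the flask, not isolated) | [Li]c1ccc(O[Si](C)(C)C(C)(C)C)c(O[Si](C)(C)C(C)(C)C)c1 | intermediate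
7 | lithium [3,4-bis(tert-butyldimethylsilyloxy)phenyl]tri(propan-2-yloxy)borate (formed in the flask, not isolated) | [Li+].CC(C)O[B-](OC(C)C)(OC(C)C)c1ccc(O[Si](C)(C)C(C)(C)C)c(O[Si](C)(C)C(C)(C)C)c1 | intermediate
8 | [3,4-bis(tert-butyldimethylsilyloxy)phenyl]boronic acid | OB(O)c1ccc(O[Si](C)(C)C(C)(C)C)c(O[Si](C)(C)C(C)(C)C)c1 | intermediate
9 | (2S)-2-[3,4-bis(tert-butyldimethylsilyloxy)phenyl]-7-{[(2E)-3,7-dimethylocta-2,6-dien-1-yl]oxy}-2,3-dihydro-4H-chromen-4-one | CC(C)=CCC/C(C)=C/COc1ccc2c(c1)O[C@H](c1ccc(O[Si](C)(C)C(C)(C)C)c(O[Si](C)(C)C(C)(C)C)c1)CC2=O | intermediate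
10 | (2S)-2-[3,4-bis(tert-butyldimethylsilyloxy)phenyl]-7-{[(2E)-3,7-dimethylocta-2,6-dien-1-yl]oxy}-4-(trimethylsilyloxy)-2H-chromene (formed in the flask, not isolated) | CC(C)=CCC/C(C)=C/COc1ccc2c(c1)O[C@H](c1ccc(O[Si](C)(C)C(C)(C)C)c(O[Si](C)(C)C(C)(C)C)c1)C=C2O[Si](C)(C)C | intermediate
11 | 3,4-epoxide of 10 with the epoxide oxygen trans to the C2 aryl group, (2R,3R,4R) in chroman numbering (formed in the flask, not isolated) | CC(C)=CCC/C(C)=C/COc1ccc2c(c1)O[C@H](c1ccc(O[Si](C)(C)C(C)(C)C)c(O[Si](C)(C)C(C)(C)C)c1)[C@H]3O[C@@]23O[Si](C)(C)C | intermediate
12 | (2R,3R)-2-[3,4-bis(tert-butyldimethylsilyloxy)phenyl]-7-{[(2E)-3,7-dimethylocta-2,6-dien-1-yl]oxy}-3-hydroxy-2,3-dihydro-4H-chromen-4-one | CC(C)=CCC/C(C)=C/COc1ccc2c(c1)O[C@H](c1ccc(O[Si](C)(C)C(C)(C)C)c(O[Si](C)(C)C(C)(C)C)c1)[C@@H](O)C2=O | intermediate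
13 | (2R,3R)-2-(3,4-dihydroxyphenyl)-7-{[(2E)-3,7-dimethylocta-2,6-dien-1-yl]oxy}-3-hydroxy-2,3-dihydro-4H-chromen-4-one | CC(C)=CCC/C(C)=C/COc1ccc2c(c1)O[C@H](c1ccc(O)c(O)c1)[C@@H](O)C2=O | target

**Count**

Total steps: 6. Longest linear sequence: 5 steps (steps 2, 3, 4, 5, 6, from 4-bromocatechol); the chromone branch (step 1) joins at step 4.

**Steps most likely to fail**

1. Step 4. Carbopalladation of the electron-rich 7-alkoxychromone may be slow, so that protodeboronation and homocoupling of the electron-rich boronic acid use up the nucleophile, and Pd(0) formed along the way could ionise the allylic aryl ether. The fallback sets out from 5 and 3 and comes back to the route at 10. Bromide 5 is lithiated as in step 3 (aryllithium 6) and transmetalated with ZnCl2 in THF to [3,4-bis(tert-butyldimethylsilyloxy)phenyl]zinc chloride F1. F1 is added to 3 at 20 °C with chlorotrimethylsilane and a chlororhodium(I)–BINAP catalyst, the BINAP enantiomer being chosen to give 2S. This is a rhodium-catalysed asymmetric 1,4-addition of an arylzinc reagent in which the O-bound rhodium enolate is silylated in situ, so the product is directly silyl enol ether 10, which enters step 5 at the oxidation stage. Water, boronic acid and palladium are avoided altogether, and the chlorosilane activates the chromone carbonyl.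

2. Step 5. The dioxirane may also epoxidise the geranyl alkenes (loss of chemoselectivity), or attack the enol ether syn to the aryl group (poor facial selectivity). The fallback sets out from 9 and comes back at 12. Flavanone 9 is deprotonated with NaHMDS in THF at −78 °C to the sodium enolate F2. F2 is hydroxylated in the same flask with 2-(phenylsulfonyl)-3-phenyloxaziridine at −78 °C and quenched cold with acetic acid. This is an enolate hydroxylation by an N-sulfonyloxaziridine, a reagent that does not transfer oxygen to unactivated alkenes at this temperature. The enolate is again attacked anti to the C2 aryl group, and the cold acidic quench limits ring opening by β-elimination of the phenoxide.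

3. Step 3. Protodeboronation and partial desilylation during the acidic hydrolysis and isolation of the electron-rich boronic acid may leave a reagent of undefined purity for the catalytic step. The fallback sets out from 5 and comes back at 8. A Miyaura borylation of 5 (B2pin2, Pd(dppf)Cl2, KOAc, dioxane, 80 °C) gives the chromatographable 2-[3,4-bis(tert-butyldimethylsilyloxy)phenyl]-4,4,5,5-tetramethyl-1,3,2-dioxaborolane F3. The pinacol is then cleaved oxidatively (NaIO4, NH4OAc, acetone/water, rt) to give boronic acid 8 without an organolithium or mineral acid.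

**Further compounds**

F1 | step 4 | [3,4-bis(tert-butyldimethylsilyloxy)phenyl]zinc chloride | Cl[Zn]c1ccc(O[Si](C)(C)C(C)(C)C)c(O[Si](C)(C)C(C)(C)C)c1
F2 | step 5 | sodium enolate of 9, sodium (2S)-2-[3,4-bis(tert-butyldimethylsilyloxy)phenyl]-7-{[(2E)-3,7-dimethylocta-2,6-dien-1-yl]oxy}-2H-chromen-4-olate | CC(C)=CCC/C(C)=C/COc1ccc2c(c1)O[C@H](c1ccc(O[Si](C)(C)C(C)(C)C)c(O[Si](C)(C)C(C)(C)C)c1)C=C2[O-].[Na+]
F3 | step 3 | 2-[3,4-bis(tert-butyldimethylsilyloxy)phenyl]-4,4,5,5-tetramethyl-1,3,2-dioxaborolane | CC(C)(C)[Si](C)(C)Oc1ccc(B2OC(C)(C)C(C)(C)O2)cc1O[Si](C)(C)C(C)(C)C
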